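(The data stem from a simulated flask on assumed constants.)

The slow sag after the peak, more than the fast climb, is what you should read in the ash run, and that run is the asked flask followed so far.

| setting | ash | larch | flask |
|---|---|---|---|
| starting material | 3 M | 1.5 M | 3.0 M |
| temperature | 50 °C | 56 °C | 50 °C |
| remark | the very flask that is asked about, followed so far | run made earlier |  |
| time |  |  | 3.0 h |
ash run (percent of the starting material charged): time / h: product / % = 0.417: 22.3; 0.833: 27.6; 1.33: 29.9; 1.50: 28.9; 2.00: 29.1; 2.50: 28.0

larch run (percent of the starting material charged): time / min: product / % = 3.00: 2.4; 5.00: 5.7; 8.00: 8.1; 12.0: 10.7; 20.0: 13.4; 40.0: 15.6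

(each reading ± 0.5 percentage points)
- summer: at 3.0 h take out 90% of the product then present, then wait 1.5 h
- winter: change nothing and wait 1.5 h more
- dawn: at 3.0 h raise the temperature by 25 K, then wait 1.5 h
- a species is counted by the starting material in it: one product counts as two
- product taken out counts as made
- reactions considered so far: 2 starting material <-> product; starting material <-> dormant form
- product, in percent of the starting material first charged, at 3.0 h
- the remedy with the largest gain of product, or "none" below 2 percentage points (summer / winter / dawn / none)
- product present, with what was taken out counted in, in percent of the starting material first charged, after summer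
- product present, with what was taken out counted in, in percent of the starting material first charged, after dawn

Draw the curve. The chord to the first reading climbs at 0.535 /h, as a share of the charge. Extended, it reaches the peak reading of 29.9% at 0.559 h, which marks the knee, though the peak reading itself comes at 1.33 h. After that, product falls, so it is now being lost faster than it forms:

sag = ln(29.9% / 28.0%) / (2.50 h − 1.33 h) = 0.0561 /h

Call this the sag constant, the fractional loss of product per hour past the peak. It is a reading resting on a small difference, with a scatter of 0.5 percentage points on each end, and the fall runs far slower than the climb. No ash reading shows the level the curve runs into. My own reckoning carries the last reading forward: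

product at 3.0 h = 28.0% × exp(−sag × (3.0 h − 2.50 h)) = 27.2%

Waiting a further 1.5 h then costs 2.2 points.

The forecast reads the plateau as “fast dimer equilibrium”. It gives 27.5% (26.5% to 28.6%) for now, 39.8% (37.5% to 42%) after summer and 8% (3% to 14%) after dawn, and it picks summer.

The flask gives 26.7% at 3.0 h, 27.5% after summer and 40.0% after dawn. The best remedy is dawn, with a gain of 13 points, against 0.83 points for summer and −3.4 points for winter.

    2 starting material ⇌ product (K = 1.20 /M, k = 4.80 × 10⁻⁵ /M/s, Ea = 66.0 kJ/mol, ΔH = −5.00 kJ/mol)
    starting material ⇌ dormant form (K = 8.00, k = 2.50 × 10⁻⁴ /s, Ea = 102 kJ/mol, ΔH = −67.0 kJ/mol)
    (constants at 50 °C)

From 26.7%, the sag constant gives 23.9% at 5.0 h. The neighbour flask left that long holds 22.3%, so the figure from the sag constant stands above it. In the asked flask at 3.00 h, the dormant form is the resting state, with 61.3% of the charge. The main reason product stands low there is the turning of starting material into dormant form, both ways: with that step taken away, product at 3.0 h stands at 65.5% in place of 26.7%. Part of what dawn brings comes out of this store: with the reverse step, dormant form to starting material, taken away, dawn brings −19 points in place of 13 points.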